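**Retrosynthetic overview**
- The target is unmasked from an epoxy spiroketal by O‑acetylation and ketal hydrolysis; the six‑membered carbocycle is the ring of a cheap arene and is never built.
- The epoxy spiroketal comes from a p‑methoxyphenol in one flask: oxidative dearomatisation with capture by propane‑1,3‑diol closes a 1,3‑dioxane (first ring), then a chiral phase‑transfer Weitz–Scheffer epoxidation closes the oxirane (second ring) and sets both stereocentres.
- The ketal masks the carbonyl next to the CH2OH‑bearing carbon, so peroxide can only enter at the farnesyl‑bearing alkene; the dioxane is removed in the last step.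
- The phenol comes from ortho‑C‑farnesylation of 3‑(hydroxymethyl)‑4‑methoxyphenol, itself from NaBH4 reduction of 5‑hydroxy‑2‑methoxybenzaldehyde.

Of the two pseudo‑enantiomeric cinchona phase‑transfer catalysts, the route uses the one that gives the (1R,6S) epoxide (C1 = farnesyl‑bearing carbon).

Step 1
Reactants: 1 5‑hydroxy‑2‑methoxybenzaldehyde
Product: 2 3‑(hydroxymethyl)‑4‑methoxyphenol
Conditions: NaBH4, MeOH, 0 °C
Reagents that add atoms: none
Why: Chemoselective borohydride reduction of the aryl aldehyde to the benzylic alcohol; the phenol and aryl ether are inert and no stereocentre is formed.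

Step 2
Reactants: 2 3‑(hydroxymethyl)‑4‑methoxyphenol; 3 (2E,6E)‑farnesyl bromide
Product: 4 5‑(hydroxymethyl)‑4‑methoxy‑2‑[(2E,6E)‑3,7,11‑trimethyldodeca‑2,6,10‑trien‑1‑yl]phenol
Conditions: NaH (1.0 equiv), PhMe, 0 °C; then 3, rt
Reagents that add atoms: none
Why: Ortho‑C‑alkylation of a tight sodium phenoxide ion pair in a non‑polar solvent (Claisen C‑alkylation) by SN2 at the primary allylic bromide, which keeps the 2E,6E geometry; only the unhindered ortho carbon (para to CH2OH) is open, and no stereocentre is formed.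

Step 3
Reactants: 4 5‑(hydroxymethyl)‑4‑methoxy‑2‑[(2E,6E)‑farnesyl]phenol
Product: 7 (1R,6S)‑4‑(hydroxymethyl)‑1‑[(2E,6E)‑3,7,11‑trimethyldodeca‑2,6,10‑trien‑1‑yl]spiro[7‑oxabicyclo[4.1.0]hept‑3‑ene‑5,2'‑[1,3]dioxan]‑2‑one, via mixed ketal dienone 5 (not isolated), via spiroketal dienone 6 (not isolated)
Conditions: PhI(OAc)2, HO(CH2)3OH (10 equiv), CH2Cl2, 0 °C; CSA (5 mol %), rt; then PhMe, t‑BuOOH, 1 M aq NaOH, N‑benzylcinchoninium or N‑benzylcinchonidinium chloride (10 mol %, the pseudo‑enantiomer that delivers 1R,6S), 0 °C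
Reagents that add atoms: propane‑1,3‑diol, OCCCO; tert‑butyl hydroperoxide, CC(C)(C)OO
Why: Proposed new method: a one‑flask merger of known reaction types, in which PhI(OAc)2 oxidative dearomatisation of the p‑methoxyphenol is intercepted by the diol and acid‑catalysed transketalisation (loss of MeOH) closes the 1,3‑dioxane, after which a Wynberg‑type phase‑transfer Weitz–Scheffer epoxidation adds t‑BuOO− to the only accessible β‑carbon (the unsubstituted CH next to the spiro centre, the other β‑carbon being fully substituted), the enolate closes on O–O to give the necessarily cis‑fused oxirane, and the chiral ammonium–peroxide ion pair selects the enone face so that both stereocentres (1R,6S) are set together; the closest known reactions are the stepwise quinone‑monoketal formation and cinchona phase‑transfer epoxidation of spiroketal enones.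

Step 4
Reactants: 7 epoxy spiroketal alcohol
Product: 8 [(1R,6S)‑2‑oxo‑1‑[(2E,6E)‑3,7,11‑trimethyldodeca‑2,6,10‑trien‑1‑yl]spiro[7‑oxabicyclo[4.1.0]hept‑3‑ene‑5,2'‑[1,3]dioxan]‑4‑yl]methyl acetate
Conditions: Ac2O, pyridine, DMAP (cat.), CH2Cl2, 0 °C
Reagents that add atoms: acetic anhydride, CC(=O)OC(C)=O
Why: DMAP‑catalysed acylation of the primary alcohol; the epoxide, enone, ketal and trisubstituted alkenes are inert and the stereocentres are untouched.

Step 5
Reactants: 8 epoxy spiroketal acetate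
Product: 9 (1R,6S)‑4‑(acetoxymethyl)‑1‑[(2E,6E)‑3,7,11‑trimethyldodeca‑2,6,10‑trien‑1‑yl]‑7‑oxabicyclo[4.1.0]hept‑3‑ene‑2,5‑dione (C1 = farnesyl‑bearing carbon)
Conditions: 48% aq HF, MeCN, 0 °C to rt
Reagents that add atoms: water, O
Why: Acid‑catalysed hydrolysis of the 1,3‑dioxane ketal through the oxocarbenium ion under conditions mild enough for the acetate, the oxirane and the farnesyl alkenes; the epoxide stereocentres are not involved and cannot epimerise.

**Compound list**
1 | 5‑hydroxy‑2‑methoxybenzaldehyde | COc1ccc(O)cc1C=O | starting material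
2 | 3‑(hydroxymethyl)‑4‑methoxyphenol | COc1ccc(O)cc1CO | intermediate
3 | (2E,6E)‑farnesyl bromide | BrC/C=C(\C)CC/C=C(\C)CCC=C(C)C | starting material
4 | 5‑(hydroxymethyl)‑4‑methoxy‑2‑[(2E,6E)‑farnesyl]phenol | COc1cc(C/C=C(\C)CC/C=C(\C)CCC=C(C)C)c(O)cc1CO | intermediate
5 | 4‑(3‑hydroxypropoxy)‑5‑(hydroxymethyl)‑4‑methoxy‑2‑[(2E,6E)‑farnesyl]cyclohexa‑2,5‑dien‑1‑one (racemic at the ketal carbon, which is lost in the next event) | OCC1=CC(=O)C(C/C=C(\C)CC/C=C(\C)CCC=C(C)C)=CC1(OC)OCCCO | intermediate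
6 | 7‑(hydroxymethyl)‑10‑[(2E,6E)‑farnesyl]‑1,5‑dioxaspiro[5.5]undeca‑7,10‑dien‑9‑one | OCC1=CC(=O)C(C/C=C(\C)CC/C=C(\C)CCC=C(C)C)=CC12OCCCO2 | intermediate
7 | (1R,6S)‑4‑(hydroxymethyl)‑1‑[(2E,6E)‑farnesyl]spiro[7‑oxabicyclo[4.1.0]hept‑3‑ene‑5,2'‑[1,3]dioxan]‑2‑one | OCC1=CC(=O)[C@]2(C/C=C(\C)CC/C=C(\C)CCC=C(C)C)O[C@@H]2C13OCCCO3 | intermediate
8 | [(1R,6S)‑2‑oxo‑1‑[(2E,6E)‑farnesyl]spiro[7‑oxabicyclo[4.1.0]hept‑3‑ene‑5,2'‑[1,3]dioxan]‑4‑yl]methyl acetate | CC(=O)OCC1=CC(=O)[C@]2(C/C=C(\C)CC/C=C(\C)CCC=C(C)C)O[C@@H]2C13OCCCO3 | intermediate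
9 | (1R,6S)‑4‑(acetoxymethyl)‑1‑[(2E,6E)‑farnesyl]‑7‑oxabicyclo[4.1.0]hept‑3‑ene‑2,5‑dione | CC(=O)OCC1=CC(=O)[C@]2(C/C=C(\C)CC/C=C(\C)CCC=C(C)C)O[C@@H]2C1=O | target

**Step count**
Total steps: 5. Longest linear sequence: 5 (1 to 9; 3 enters at step 2).

**Steps most likely to fail, with fallbacks**

Step 3 is the main risk: three events in one flask, and the enantioselectivity of the phase‑transfer epoxidation is untested for an α‑farnesyl enone carrying a free hydroxymethyl group. The fallback sets out from 4 and comes back at 7. The two ring closures are run apart: PhI(OAc)2 with propane‑1,3‑diol followed by PPTS gives spiroketal dienone 6, now isolated. The oxirane is then installed by a hydroxyl‑directed, tartrate‑mediated nucleophilic epoxidation (Ph3COOH, NaHMDS, diisopropyl tartrate, PhMe, −78 °C). Here the free CH2OH binds the chiral sodium tartrate–peroxide aggregate and delivers it to one face of the neighbouring β‑carbon; the tartrate antipode is chosen to give 7. No new compound is made.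

Step 2 is the second risk: O‑alkylation competes with C‑alkylation and the yield is typically moderate. The fallback sets out from 2 and comes back at 4. Deliberate O‑alkylation with 3 (K2CO3, acetone) gives 3‑(hydroxymethyl)‑4‑methoxyphenyl (2E,6E)‑farnesyl ether F1. A clay‑promoted [1,3]‑shift (montmorillonite K10 or Florisil, PhMe, 0 °C) then moves the farnesyl group to the free ortho carbon.

Step 5 is the third risk: a dioxane next to an oxirane hydrolyses slowly, and the acid may attack the farnesyl chain or the epoxide. The fallback sets out from 4 and comes back at 9, replacing the cyclic ketal by an acyclic one that falls off far more easily. PhI(OAc)2 in MeOH gives 5‑(hydroxymethyl)‑4,4‑dimethoxy‑2‑[(2E,6E)‑farnesyl]cyclohexa‑2,5‑dien‑1‑one F2. The same phase‑transfer epoxidation gives (1R,6S)‑4‑(hydroxymethyl)‑5,5‑dimethoxy‑1‑[(2E,6E)‑farnesyl]‑7‑oxabicyclo[4.1.0]hept‑3‑en‑2‑one F3. Acetylation gives [(1R,6S)‑5,5‑dimethoxy‑2‑oxo‑1‑[(2E,6E)‑farnesyl]‑7‑oxabicyclo[4.1.0]hept‑3‑en‑4‑yl]methyl acetate F4. Oxalic acid on wet silica gel in CH2Cl2 at rt then releases 9.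

**Further compounds**
F0 | step 3 | none | none
F1 | step 2 | 3‑(hydroxymethyl)‑4‑methoxyphenyl (2E,6E)‑farnesyl ether | COc1ccc(OC/C=C(\C)CC/C=C(\C)CCC=C(C)C)cc1CO
F2 | step 5 | 5‑(hydroxymethyl)‑4,4‑dimethoxy‑2‑[(2E,6E)‑farnesyl]cyclohexa‑2,5‑dien‑1‑one | OCC1=CC(=O)C(C/C=C(\C)CC/C=C(\C)CCC=C(C)C)=CC1(OC)OC
F3 | step 5 | (1R,6S)‑4‑(hydroxymethyl)‑5,5‑dimethoxy‑1‑[(2E,6E)‑farnesyl]‑7‑oxabicyclo[4.1.0]hept‑3‑en‑2‑one | OCC1=CC(=O)[C@]2(C/C=C(\C)CC/C=C(\C)CCC=C(C)C)O[C@@H]2C1(OC)OC
F4 | step 5 | [(1R,6S)‑5,5‑dimethoxy‑2‑oxo‑1‑[(2E,6E)‑farnesyl]‑7‑oxabicyclo[4.1.0]hept‑3‑en‑4‑yl]methyl acetate | CC(=O)OCC1=CC(=O)[C@]2(C/C=C(\C)CC/C=C(\C)CCC=C(C)C)O[C@@H]2C1(OC)OC
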